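C1 is the prenyl bridgehead, C2-C3-C4 the enolised dione bridge (3-hydroxybenzoyl on C3), C5 the geranyl bridgehead, C6 a CH2, C7 a CH(prenyl), C8 a CMe2 and C9 the bridging ketone. Ring A is C1-C2-C3-C4-C5-C9 and ring B is C5-C6-C7-C8-C1-C9.
The strategy rests on the ring B segment C6-C7-C8(CH3)2, which has the carbon pattern of a prenyl group on C5 whose alkene carbon C7 gained a second prenyl unit and whose alkene carbon C8 became bonded to C1. Cutting the C7 side-chain bond and C1-C8 opens the bicycle to a ring A dienone (geranyl and prenyl on C5, prenyl on C1) plus a dimethylallyl cation.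
One prenyltransferase operation with dimethylallyl diphosphate makes both bonds, ring B, C7 and C1. The enzyme converts only the (S)-C5 half of the racemic dienone, which gives the single enantiomer.
The dienone comes from dearomatising C-geranylation of the symmetric 3,5-diprenyl aroylphloroglucinol, whose two prenylated carbons are homotopic, so no regiochemical question arises. The 3'-phenol is a TIPS ether during the three C-alkylations. Both carbocycles of the benzophenone are bought, phloroglucinol becomes ring A in step 4, and ring B closes last.

Key step: step 7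

Assumption: the enol forms drawn for 10, 11, 13 and 14 stand for rapidly equilibrating tautomers, the CIP descriptors refer to the tautomer drawn, and racemic 10 and 11 are drawn as their (S)-C5 enantiomer.

Step 1
Reactants: 1 phloroglucinol; 2 3-hydroxybenzoic acid
Product: 3 (3-hydroxyphenyl)(2,4,6-trihydroxyphenyl)methanone
Conditions: P2O5 in MeSO3H (Eaton's reagent), 70 °C; ice water
Reagents that add atoms: none
Why: This is a Friedel-Crafts acylation of the very electron-rich, threefold symmetric phloroglucinol by the activated acid, in which the first aroyl group deactivates the ring against a second one and the meta position of the acid's hydroxyl rules out closure to a xanthone.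

Step 2
Reactants: 3 (3-hydroxyphenyl)(2,4,6-trihydroxyphenyl)methanone
Product: 5 (2,4,6-trihydroxyphenyl)[3-(triisopropylsilyloxy)phenyl]methanone, via disodium diphenoxide 4 (not isolated)
Conditions: NaH (2.05 equiv), THF-DMF, 0 °C; then TIPSCl (1.0 equiv), 0 °C to rt; dilute HCl work-up
Reagents that add atoms: triisopropylsilyl chloride, CC(C)[Si](Cl)(C(C)C)C(C)C; sodium hydride, [Na+].[H-] (its sodium is found only in 4)
Why: This is an O-silylation of a dianion, in which the first proton leaves the 4-OH (a vinylogous acid with a delocalised, weakly nucleophilic anion) and the second leaves the 3'-OH, so the more basic 3'-phenoxide takes the silyl chloride, and any silyl group on the acidic ring oxygens is labile and is passed on to the 3'-oxygen or lost on work-up.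

Step 3
Reactants: 5 (2,4,6-trihydroxyphenyl)[3-(triisopropylsilyloxy)phenyl]methanone; 6 prenyl bromide (2.1 equiv)
Product: 8 [2,4,6-trihydroxy-3,5-bis(3-methylbut-2-enyl)phenyl][3-(triisopropylsilyloxy)phenyl]methanone, via monoprenyl benzophenone 7 (not isolated)
Conditions: KOH (2.1 equiv), H2O-MeOH, 0 °C, argon
Reagents that add atoms: none
Why: This is the C-alkylation of an ambident acylphloroglucinolate with an allylic bromide in a protic medium, long used for prenylated acylphloroglucinols; hydrogen bonding shields the oxygens, the two free ring carbons react in turn, no simple phenoxide is left to be O-alkylated, and the acidic phenols use up the hydroxide so the aryl TIPS ether is spared.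

Step 4
Reactants: 8 [2,4,6-trihydroxy-3,5-bis(3-methylbut-2-enyl)phenyl][3-(triisopropylsilyloxy)phenyl]methanone; 9 geranyl bromide (1.1 equiv)
Product: 10 rac-4-[(2E)-3,7-dimethylocta-2,6-dienyl]-3,5-dihydroxy-4,6-bis(3-methylbut-2-enyl)-2-[3-(triisopropylsilyloxy)benzoyl]cyclohexa-2,5-dien-1-one
Conditions: KOH (2.0 equiv, second equivalent added slowly), MeOH-H2O, 0 °C to rt, argon; dilute HCl work-up
Reagents that add atoms: none
Why: This is an alkylative dearomatisation of the kind that gives hop beta-acids, in which the aroyl-bearing carbon is electron-poor and all ring oxygens are doubly flanked, so the allylic bromide is taken by a prenyl-bearing carbon; the two such carbons are homotopic with enantiotopic faces, so C5 forms as a racemate with one constitution, and the much more acidic product ends as an enolate that resists further alkylation.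

Step 5
Reactants: 10 rac-TIPS-protected dienone
Product: 11 rac-4-[(2E)-3,7-dimethylocta-2,6-dienyl]-3,5-dihydroxy-2-(3-hydroxybenzoyl)-4,6-bis(3-methylbut-2-enyl)cyclohexa-2,5-dien-1-one (PPAP numbering: geranyl and prenyl on C5, prenyl on C1, aroyl on C3)
Conditions: n-Bu4NF (1.5 equiv), AcOH (1.5 equiv), THF, 0 °C, argon
Reagents that add atoms: none
Why: This is a fluoride-induced cleavage of an aryl silyl ether under acetic acid buffering, which touches neither the four trisubstituted alkenes, the enolised triketone nor the quaternary C5.

Step 6
Reactants: 6 prenyl bromide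
Product: 12 dimethylallyl diphosphate (isolated and used as the triammonium salt)
Conditions: (n-Bu4N)3HP2O7 (2 equiv), MeCN, rt; Dowex 50W-X8 (NH4+ form), aq. NH4HCO3; cellulose chromatography
Reagents that add atoms: tris(tetrabutylammonium) hydrogen diphosphate, CCCC[N+](CCCC)(CCCC)CCCC.CCCC[N+](CCCC)(CCCC)CCCC.CCCC[N+](CCCC)(CCCC)CCCC.OP(=O)([O-])OP(=O)([O-])[O-]
Why: This is an SN2 displacement of the primary allylic bromide by the organic-soluble diphosphate anion, the standard preparation of allylic diphosphates, followed by cation exchange to the water-soluble ammonium salt.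

Step 7
Reactants: 11 racemic dienone (only the (S)-enantiomer is converted); 12 dimethylallyl diphosphate
Product: 14 (1S,5S,7S)-5-[(2E)-3,7-dimethylocta-2,6-dienyl]-4-hydroxy-3-(3-hydroxybenzoyl)-8,8-dimethyl-1,7-bis(3-methylbut-2-enyl)bicyclo[3.3.1]non-3-ene-2,9-dione with the C7 side chain endo, via C8 tertiary cation 13 (not isolated)
Conditions: microsomes of Saccharomyces cerevisiae expressing the selected UbiA-type membrane prenyltransferase, MgCl2 (10 mM), Tris-HCl pH 7.5, dithiothreitol, 5% DMSO, 30 °C; EtOAc extraction; reversed-phase HPLC (removes unreacted (R)-11)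
Reagents that add atoms: none
Why: Proposed new method: magnesium ions held by the aspartate-rich motifs of the enzyme ionise 12, the C7=C8 alkene of the C5 prenyl group of (S)-11 adds through C7 to the CH2 end of the allyl cation so that the charge lands on tertiary C8 (13), and the C9=C1 enolate then bonds through C1 to C8 and becomes the C9 ketone. The closest known reaction type is the last step in the plant biosynthesis of bicyclic polyprenylated acylphloroglucinols, where a UbiA-type membrane prenyltransferase prenylates a side-chain alkene of a dearomatised acylphloroglucinol and closes the bicyclo[3.3.1]nonane in the same active site; that case has an aliphatic acyl substrate reacting through its geranyl alkene and closing onto the acyl-bearing carbon, not an aroyl substrate that must react through its prenyl alkene and close onto C1. Ring B closes in a 6-(enolendo)-exo-trig fashion, with both enol carbons C9 and C1 inside the new ring and a planar cation as acceptor, a geometry that is favourable for six-membered rings. C1 is set by C5, because the C6-C7-C8 tether can reach C1 only on the ring A face from which it starts, so (S)-C5 leads to (S)-C1, whereas C7 is set by the enzyme, which must present to the allyl cation the alkene face that leaves the new side chain on the side of the C2-C3-C4 bridge (endo, S). Four choices are needed: (S)- over (R)-11, the C5 prenyl alkene over the equally placed geranyl C2'=C3' alkene (the distal geranyl alkene and the C1 prenyl alkene cannot lead to ring B), the endo face, and C1 over C3 or an enol oxygen as terminator. The substrate favours only the last choice, since C1 is an alkyl-substituted electron-rich enolate carbon while C3 is drained by three carbonyl groups, so the other three rest on the pocket and are to be secured by screening homologues from plants that make 7-endo benzophenone-type congeners and by mutagenesis of pocket residues, with identity and enantiopurity checked by chiral HPLC.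

Compound list
1 | phloroglucinol | Oc1cc(O)cc(O)c1 | starting material
2 | 3-hydroxybenzoic acid | OC(=O)c1cccc(O)c1 | starting material
3 | (3-hydroxyphenyl)(2,4,6-trihydroxyphenyl)methanone | O=C(c1cccc(O)c1)c1c(O)cc(O)cc1O | intermediate
4 | disodium 4,3'-diphenoxide of 3 (not isolated) | [Na+].[Na+].[O-]c1cc(O)c(C(=O)c2cccc([O-])c2)c(O)c1 | intermediate
5 | (2,4,6-trihydroxyphenyl)[3-(triisopropylsilyloxy)phenyl]methanone | CC(C)[Si](Oc1cccc(C(=O)c2c(O)cc(O)cc2O)c1)(C(C)C)C(C)C | intermediate
6 | prenyl bromide | CC(C)=CCBr | starting material
7 | 3-prenyl derivative of 5 (not isolated) | CC(C)=CCc1c(O)cc(O)c(C(=O)c2cccc(O[Si](C(C)C)(C(C)C)C(C)C)c2)c1O | intermediate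
8 | 3,5-diprenyl derivative of 5 | CC(C)=CCc1c(O)c(CC=C(C)C)c(O)c(C(=O)c2cccc(O[Si](C(C)C)(C(C)C)C(C)C)c2)c1O | intermediate
9 | geranyl bromide | CC(C)=CCC/C(C)=C/CBr | starting material
10 | racemic C5-geranyl C5-prenyl C1-prenyl dienone, 3'-TIPS ether (S enantiomer drawn) | CC(C)=CCC/C(C)=C/C[C@]1(CC=C(C)C)C(O)=C(C(=O)c2cccc(O[Si](C(C)C)(C(C)C)C(C)C)c2)C(=O)C(CC=C(C)C)=C1O | intermediate
11 | racemic C5-geranyl C5-prenyl C1-prenyl dienone with free 3'-phenol (S enantiomer drawn, the one that reacts) | CC(C)=CCC/C(C)=C/C[C@]1(CC=C(C)C)C(O)=C(C(=O)c2cccc(O)c2)C(=O)C(CC=C(C)C)=C1O | intermediate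
12 | dimethylallyl diphosphate (handled as triammonium salt) | CC(C)=CCOP(=O)(O)OP(=O)(O)O | intermediate
13 | enzyme-bound C8 tertiary cation, C7 prenylated (not isolated) | CC(C)=CCC/C(C)=C/C[C@]1(C[C@H](CC=C(C)C)[C+](C)C)C(O)=C(C(=O)c2cccc(O)c2)C(=O)C(CC=C(C)C)=C1O | intermediate
14 | (1S,5S,7S) target CNP0236890.1 | CC(C)=CCC/C(C)=C/C[C@]12C[C@H](CC=C(C)C)C(C)(C)[C@](CC=C(C)C)(C(=O)C(C(=O)c3cccc(O)c3)=C1O)C2=O | target

Total step count: 7. Longest linear sequence: 6 (steps 1, 2, 3, 4, 5, 7).

Steps most likely to fail

1. Step 7. Several things may go wrong:
- there may be no turnover with the aroyl substrate;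
- prenyl may be transferred to the geranyl C2'=C3' alkene or to oxygen;
- the ring may close through C3, or the wrong alkene face may react;
- the two enantiomers of 11 may be told apart incompletely.

The fallback uses known chemistry, sets out from 5 and returns at 14. It places the second C5 unit before ring closure as part of an enantiopure lavandulyl group and makes the C8 cation by protonation. Compound 5 is C-geranylated with one equivalent of 9 (KOH, H2O-MeOH, 0 °C) to the 3-geranyl benzophenone F1. It is then C-prenylated with one equivalent of 6 under the same conditions to the 3-geranyl-5-prenyl benzophenone F2. Commercial (R)-lavandulol, OC[C@H](CC=C(C)C)C(C)=C, is converted with Tf2O and 2,6-lutidine in CH2Cl2 at -78 °C into (R)-lavandulyl triflate F3. Alkylative dearomatisation of F2 with F3 (LiN(SiMe3)2, THF, 0 °C) cannot tell the geranyl-bearing from the prenyl-bearing carbon, nor the two ring faces. A statistical set of isomers is therefore expected, from which the (R)-C5 geranyl lavandulyl dienone F4 is separated by HPLC. Formic acid at room temperature, the medium known to close this C1-C8 bond in the all-prenyl benzoyl series, protonates the isopropenyl group to the C8 cation. C1 traps this cation to give the target TIPS ether F5. Here C7 comes from lavandulol and C1 follows from C5. Treatment with n-Bu4NF and AcOH as in step 5 gives 14. The cost is the statistical loss in the alkylation and the exposure of the geranyl chain to acid.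

2. Step 4. O-geranylation may occur, the reaction may stall when the more acidic product takes up the base, the bromide may solvolyse, and the silyl group may be slowly lost. The fallback sets out from 8 and returns at 10. It replaces the SN2 alkylation under stoichiometric base by a Tsuji-Trost allylic substitution under neutral conditions. Commercial geraniol is converted with ClCO2Me and pyridine into geranyl methyl carbonate F6. Compounds 8 and F6 are then treated with Pd(PPh3)4 (5 mol %) in THF at rt. Ionisation and loss of CO2 give the geranyl complex of divalent palladium and methoxide, which deprotonates only the acidic ring of 8. The soft ring carbon attacks the unsubstituted CH2 terminus. Aryl geranyl ethers that form are ionised again by zerovalent palladium, so O-alkylation is corrected instead of accumulating.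

3. Step 2. Silylation may occur at the 4-oxygen, twofold silylation may occur, or the silyl group may scramble among the four phenols. The fallback sets out from 1 and returns at 5. It builds the ketone from partners that are differentiated from the start. Compound 1 is converted with MOMCl and i-Pr2NEt in CH2Cl2 into 1,3,5-tris(methoxymethoxy)benzene F7. Commercial 3-hydroxybenzaldehyde is silylated (TIPSCl, imidazole, DMF) to 3-(triisopropylsilyloxy)benzaldehyde F8. Directed ortho-lithiation of F7 (n-BuLi, THF, 0 °C) gives 2,4,6-tris(methoxymethoxy)phenyllithium F9. This adds to F8 at -78 °C to give the racemic diaryl carbinol F10. Dess-Martin periodinane in CH2Cl2 oxidises it to the tris-MOM benzophenone F11. HCl in MeOH at 40 °C removes the three MOM groups, while the acid-stable aryl TIPS ether stays, giving 5.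

Further compounds
F1 | step 7 | [3-geranyl-2,4,6-trihydroxyphenyl][3-(triisopropylsilyloxy)phenyl]methanone | CC(C)=CCC/C(C)=C/Cc1c(O)cc(O)c(C(=O)c2cccc(O[Si](C(C)C)(C(C)C)C(C)C)c2)c1O
F2 | step 7 | [3-geranyl-2,4,6-trihydroxy-5-prenylphenyl][3-(triisopropylsilyloxy)phenyl]methanone | CC(C)=CCC/C(C)=C/Cc1c(O)c(CC=C(C)C)c(O)c(C(=O)c2cccc(O[Si](C(C)C)(C(C)C)C(C)C)c2)c1O
F3 | step 7 | (R)-lavandulyl trifluoromethanesulfonate | FC(F)(F)S(=O)(=O)OC[C@H](CC=C(C)C)C(C)=C
F4 | step 7 | (R)-C5 geranyl lavandulyl C1-prenyl dienone, 3'-TIPS ether | CC(C)=CCC/C(C)=C/C[C@]1(C[C@H](CC=C(C)C)C(C)=C)C(O)=C(C(=O)c2cccc(O[Si](C(C)C)(C(C)C)C(C)C)c2)C(=O)C(CC=C(C)C)=C1O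
F5 | step 7 | 3'-TIPS ether of 14 | CC(C)=CCC/C(C)=C/C[C@]12C[C@H](CC=C(C)C)C(C)(C)[C@](CC=C(C)C)(C(=O)C(C(=O)c3cccc(O[Si](C(C)C)(C(C)C)C(C)C)c3)=C1O)C2=O
F6 | step 4 | geranyl methyl carbonate | CC(C)=CCC/C(C)=C/COC(=O)OC
F7 | step 2 | 1,3,5-tris(methoxymethoxy)benzene | COCOc1cc(OCOC)cc(OCOC)c1
F8 | step 2 | 3-(triisopropylsilyloxy)benzaldehyde | O=Cc1cccc(O[Si](C(C)C)(C(C)C)C(C)C)c1
F9 | step 2 | 2,4,6-tris(methoxymethoxy)phenyllithium | [Li]c1c(OCOC)cc(OCOC)cc1OCOC
F10 | step 2 | racemic [2,4,6-tris(methoxymethoxy)phenyl][3-(triisopropylsilyloxy)phenyl]methanol | COCOc1cc(OCOC)c(C(O)c2cccc(O[Si](C(C)C)(C(C)C)C(C)C)c2)c(OCOC)c1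
F11 | step 2 | [2,4,6-tris(methoxymethoxy)phenyl][3-(triisopropylsilyloxy)phenyl]methanone | COCOc1cc(OCOC)c(C(=O)c2cccc(O[Si](C(C)C)(C(C)C)C(C)C)c2)c(OCOC)c1
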